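The plan rests on reading the α-ketol C4(=O)–C3H(OH) in ring C of the dihydroflavonol half as a benzoin retron. A chiral triazolylidene converts the A-ring formyl carbon (future C4, on C4a) into an acyl anion that closes the pyranone onto a tethered α-aryloxy aldehyde (future C3), creating the C3 carbinol and fixing the enolisable C2 centre in the same operation. The precursor is an acyclic dialdehyde: an ortho-formyl aryl ether of an aryl glycolaldehyde, obtained by iridium-catalysed allylic etherification and alkene cleavage on a 2,2′-dioxygenated biaryl whose second ring already carries the (2S)-flavanone from a rhodium-catalysed chromone arylation. Hydrogenolysis of six benzyl ethers ends the route.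

Key step: step 11

Remark: Bn = benzyl and Bpin = 4,4,5,5-tetramethyl-1,3,2-dioxaborolan-2-yl; each chiral ligand or precatalyst exists in both enantiomeric forms, and the enantiomer named is the one assumed, by analogy with simpler substrates, to give the configuration stated.

Step 1
Reactants: 1 4-(benzyloxy)-3-bromobenzaldehyde; 2 [2-(benzyloxy)-5-chlorophenyl]boronic acid
Product: 3 2′,6-bis(benzyloxy)-5′-chlorobiphenyl-3-carbaldehyde
Conditions: Pd(PPh3)4 (3 mol%), K2CO3, toluene/EtOH/H2O, 80 °C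
Reagents that add atoms: none
Why: Suzuki–Miyaura coupling in which oxidative addition into C–Br is far faster than into C–Cl, so the chloride should survive as the latent boron site and the aldehyde is inert.

Step 2
Reactants: 3 2′,6-bis(benzyloxy)-5′-chlorobiphenyl-3-carbaldehyde
Product: 4 2′,6-bis(benzyloxy)-5′-(Bpin)biphenyl-3-carbaldehyde
Conditions: B2pin2, Pd2(dba)3/XPhos (2/8 mol%), KOAc, dioxane, 100 °C
Reagents that add atoms: bis(pinacolato)diboron CC1(C)OB(OC1(C)C)B1OC(C)(C)C(C)(C)O1
Why: Miyaura borylation of the aryl chloride with a bulky biarylphosphine catalyst, where acetate is too weak a base for homocoupling and the aldehyde is tolerated.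

Step 3
Reactants: 4 2′,6-bis(benzyloxy)-5′-(Bpin)biphenyl-3-carbaldehyde
Product: 5 ethyl (E)-3-[2′,6-bis(benzyloxy)-5′-(Bpin)biphenyl-3-yl]acrylate
Conditions: (EtO)2P(O)CH2CO2Et, NaH, THF, 0 °C→rt
Reagents that add atoms: triethyl phosphonoacetate CCOC(=O)CP(=O)(OCC)OCC
Why: Horner–Wadsworth–Emmons olefination should give the E enoate, and the stabilised phosphonate anion does not attack the aryl boronate.

Step 4
Reactants: 5 ethyl (E)-3-[2′,6-bis(benzyloxy)-5′-(Bpin)biphenyl-3-yl]acrylate
Product: 6 (E)-3-[2′,6-bis(benzyloxy)-5′-(Bpin)biphenyl-3-yl]prop-2-en-1-ol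
Conditions: DIBAL-H (2.2 equiv), CH2Cl2, −78 °C; Rochelle salt
Reagents that add atoms: none
Why: 1,2-reduction of the enoate by DIBAL-H at low temperature gives the allylic alcohol and leaves the aryl boronate and benzyl ethers untouched.

Step 5
Reactants: 6 (E)-3-[2′,6-bis(benzyloxy)-5′-(Bpin)biphenyl-3-yl]prop-2-en-1-ol
Product: 7 (E)-3-[2′,6-bis(benzyloxy)-5′-(Bpin)biphenyl-3-yl]allyl methyl carbonate
Conditions: ClCO2Me, pyridine, CH2Cl2, 0 °C
Reagents that add atoms: methyl chloroformate COC(=O)Cl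
Why: O-acylation of the primary allylic alcohol installs the carbonate leaving group needed for the allylic substitution.

Step 6
Reactants: 8 2,4,6-trihydroxybenzaldehyde
Product: 9 4,6-bis(benzyloxy)-2-hydroxybenzaldehyde
Conditions: BnBr (2.1 equiv), K2CO3, DMF, rt
Reagents that add atoms: benzyl bromide BrCc1ccccc1
Why: Williamson etherification stops at the dibenzyl ether because the last ortho hydroxyl is locked in a hydrogen bond to the formyl group.

Step 7
Reactants: 7 (E)-3-[2′,6-bis(benzyloxy)-5′-(Bpin)biphenyl-3-yl]allyl methyl carbonate; 9 4,6-bis(benzyloxy)-2-hydroxybenzaldehyde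
Product: 11 (S)-4,6-bis(benzyloxy)-2-{1-[2′,6-bis(benzyloxy)-5′-(Bpin)biphenyl-3-yl]allyloxy}benzaldehyde, via lithium phenoxide 10 (not isolated)
Conditions: 9, LiHMDS, THF, 0 °C; then 7, [Ir(cod)Cl]2 (2 mol%), (Sa,Sc,Sc)-BINOL N,N-bis(1-phenylethyl)phosphoramidite (4 mol%), THF, rt→50 °C
Reagents that add atoms: none
Why: Ir-catalysed asymmetric allylic etherification, in which the phenoxide attacks the substituted terminus of the (π-allyl)Ir–phosphoramidite complex to give the branched ether and the ligand sets the new C–O stereocentre as S (the future C2 of ring C).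

Step 8
Reactants: 12 5,7-dihydroxy-4H-chromen-4-one
Product: 13 5,7-bis(benzyloxy)-4H-chromen-4-one
Conditions: BnBr (2.5 equiv), K2CO3, DMF, 70 °C
Reagents that add atoms: benzyl bromide BrCc1ccccc1
Why: Williamson etherification of both phenols, the hydrogen-bonded 5-OH needing warming, removes the acidic protons ahead of the rhodium step.

Step 9
Reactants: 11 (S)-4,6-bis(benzyloxy)-2-{1-[2′,6-bis(benzyloxy)-5′-(Bpin)biphenyl-3-yl]allyloxy}benzaldehyde; 13 5,7-bis(benzyloxy)-4H-chromen-4-one
Product: 14 (S)-4,6-bis(benzyloxy)-2-{1-[2′,6-bis(benzyloxy)-5′-((2S)-5,7-bis(benzyloxy)-4-oxochroman-2-yl)biphenyl-3-yl]allyloxy}benzaldehyde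
Conditions: [Rh(OH)(cod)]2 (2.5 mol%), (S)-MeO-F12-BIPHEP (5.5 mol%), 13 (2 equiv), toluene/H2O 10:1, 50 °C, no added base
Reagents that add atoms: none
Why: Rh-catalysed asymmetric 1,4-addition (Hayashi–Miyaura) of the aryl boronate to the chromone, in which the bisphosphine selects the enantioface in the aryl-rhodium insertion into C2=C3 and sets the flavanone C2 as S, while base-free conditions prevent ring opening of the flavanone.

Step 10
Reactants: 14 (S)-4,6-bis(benzyloxy)-2-{1-[2′,6-bis(benzyloxy)-5′-((2S)-5,7-bis(benzyloxy)-4-oxochroman-2-yl)biphenyl-3-yl]allyloxy}benzaldehyde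
Product: 16 (R)-4,6-bis(benzyloxy)-2-{1-[2′,6-bis(benzyloxy)-5′-((2S)-5,7-bis(benzyloxy)-4-oxochroman-2-yl)biphenyl-3-yl]-2-oxoethoxy}benzaldehyde, via vicinal diol 15 (not isolated)
Conditions: OsO4 (2 mol%), NaIO4 (4 equiv), 2,6-lutidine, dioxane/H2O 3:1, rt; short silica plug, used at once
Reagents that add atoms: osmium tetroxide O=[Os](=O)(=O)=O; sodium periodate [Na+].[O-]I(=O)(=O)=O
Why: Lemieux–Johnson cleavage (dihydroxylation, then periodate glycol cleavage) of the only alkene should unmask the second aldehyde under lutidine-buffered conditions that spare the flavanone.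

Step 11
Reactants: 16 (R)-4,6-bis(benzyloxy)-2-{1-[2′,6-bis(benzyloxy)-5′-((2S)-5,7-bis(benzyloxy)-4-oxochroman-2-yl)biphenyl-3-yl]-2-oxoethoxy}benzaldehyde
Product: 17 hexa-O-benzyl ether of the target (free 3-OH on the 2R,3R ring; 2S flavanone)
Conditions: (5aR,10bS)-aminoindanol-derived N-C6F5 triazolium BF4 (20 mol%), i-Pr2NEt (1 equiv), toluene, 0 °C→rt, Ar
Reagents that add atoms: none
Why: Proposed new method: the carbene adds to the aryl aldehyde, proton transfer gives the Breslow intermediate (acyl anion at the future C4), and this attacks the tethered aldehyde carbon (future C3), after which loss of the carbene leaves the C4 ketone and the C3 hydroxyl. The closest known reaction is the triazolium-catalysed intramolecular crossed benzoin of salicylaldehyde-tethered ketones to 3-hydroxychroman-4-ones, including its dynamic kinetic variant with configurationally labile α-aryloxy β-keto esters; new here is an enolisable α-aryloxy aldehyde as the acceptor. The pyranone ring C closes in a 6-exo-trig mode on the C=O group. C3 is set by the catalyst-controlled face of attack with the C2 aryl group pseudo-equatorial in a chair-like transition state (2,3-trans), and a cis product would epimerise at C3 to the more stable trans ketol. C2 enters as R from step 7 and, being enolisable under the amine base, is funnelled through the matched (R)-aldehyde by dynamic kinetic resolution. The step needs the aryl and not the aliphatic aldehyde to be the acyl donor, because a Breslow intermediate at the α-aryloxy aldehyde could expel the aryloxide; carbene addition is reversible and C–C bond formation should be fastest for the electron-rich aryl Breslow intermediate paired with the strongly electrophilic α-oxy aldehyde, whereas the reverse pairing must attack a deactivated, doubly ortho-substituted aryl aldehyde.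

Step 12
Reactants: 17 hexa-O-benzyl ether of the target
Product: 18 CNP0201582.1 (target)
Conditions: H2 (1 atm), 10% Pd/C, EtOAc/MeOH, rt
Reagents that add atoms: none
Why: Hydrogenolysis of the six aryl benzyl ethers at 1 atm in neutral solvent should leave the cyclic benzylic C2–O bonds, the aryl ketones and the secondary alcohol intact, so all three stereocentres survive.

Compound list
1 | 4-(benzyloxy)-3-bromobenzaldehyde | O=Cc1ccc(OCc2ccccc2)c(Br)c1 | starting material
2 | [2-(benzyloxy)-5-chlorophenyl]boronic acid | OB(O)c1cc(Cl)ccc1OCc1ccccc1 | starting material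
3 | 2′,6-bis(benzyloxy)-5′-chlorobiphenyl-3-carbaldehyde | O=Cc1ccc(OCc2ccccc2)c(-c2cc(Cl)ccc2OCc2ccccc2)c1 | intermediate
4 | 2′,6-bis(benzyloxy)-5′-(Bpin)biphenyl-3-carbaldehyde | O=Cc1ccc(OCc2ccccc2)c(-c2cc(B3OC(C)(C)C(C)(C)O3)ccc2OCc2ccccc2)c1 | intermediate
5 | ethyl (E)-3-[2′,6-bis(benzyloxy)-5′-(Bpin)biphenyl-3-yl]acrylate | CCOC(=O)/C=C/c1ccc(OCc2ccccc2)c(-c2cc(B3OC(C)(C)C(C)(C)O3)ccc2OCc2ccccc2)c1 | intermediate
6 | (E)-3-[2′,6-bis(benzyloxy)-5′-(Bpin)biphenyl-3-yl]prop-2-en-1-ol | OC/C=C/c1ccc(OCc2ccccc2)c(-c2cc(B3OC(C)(C)C(C)(C)O3)ccc2OCc2ccccc2)c1 | intermediate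
7 | (E)-3-[2′,6-bis(benzyloxy)-5′-(Bpin)biphenyl-3-yl]allyl methyl carbonate | COC(=O)OC/C=C/c1ccc(OCc2ccccc2)c(-c2cc(B3OC(C)(C)C(C)(C)O3)ccc2OCc2ccccc2)c1 | intermediate
8 | 2,4,6-trihydroxybenzaldehyde | O=Cc1c(O)cc(O)cc1O | starting material
9 | 4,6-bis(benzyloxy)-2-hydroxybenzaldehyde | O=Cc1c(O)cc(OCc2ccccc2)cc1OCc1ccccc1 | intermediate
10 | lithium 3,5-bis(benzyloxy)-2-formylphenoxide (not isolated) | [Li+].[O-]c1cc(OCc2ccccc2)cc(OCc2ccccc2)c1C=O | intermediate
11 | (S)-branched allyl aryl ether carrying the A-ring aldehyde and the aryl Bpin | C=C[C@H](Oc1cc(OCc2ccccc2)cc(OCc2ccccc2)c1C=O)c1ccc(OCc2ccccc2)c(-c2cc(B3OC(C)(C)C(C)(C)O3)ccc2OCc2ccccc2)c1 | intermediate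
12 | 5,7-dihydroxy-4H-chromen-4-one | O=c1ccoc2cc(O)cc(O)c12 | starting material
13 | 5,7-bis(benzyloxy)-4H-chromen-4-one | O=c1ccoc2cc(OCc3ccccc3)cc(OCc3ccccc3)c12 | intermediate
14 | (S)-allyl aryl ether carrying the (2S)-5,7-bis(benzyloxy)flavanone | C=C[C@H](Oc1cc(OCc2ccccc2)cc(OCc2ccccc2)c1C=O)c1ccc(OCc2ccccc2)c(-c2cc([C@@H]3CC(=O)c4c(OCc5ccccc5)cc(OCc5ccccc5)cc4O3)ccc2OCc2ccccc2)c1 | intermediate
15 | vicinal diol from dihydroxylation of the vinyl group of 14, carbinol centre undefined (not isolated) | OCC(O)[C@H](Oc1cc(OCc2ccccc2)cc(OCc2ccccc2)c1C=O)c1ccc(OCc2ccccc2)c(-c2cc([C@@H]3CC(=O)c4c(OCc5ccccc5)cc(OCc5ccccc5)cc4O3)ccc2OCc2ccccc2)c1 | intermediate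
16 | dialdehyde: (R)-α-aryl-α-(2-formylaryloxy)acetaldehyde carrying the (2S)-flavanone | O=C[C@H](Oc1cc(OCc2ccccc2)cc(OCc2ccccc2)c1C=O)c1ccc(OCc2ccccc2)c(-c2cc([C@@H]3CC(=O)c4c(OCc5ccccc5)cc(OCc5ccccc5)cc4O3)ccc2OCc2ccccc2)c1 | intermediate
17 | hexa-O-benzyl ether of the target: (2R,3R)-3-hydroxyflavanone unit joined 3′→3′ to the (2S)-flavanone unit | O=C1C[C@@H](c2ccc(OCc3ccccc3)c(-c3cc([C@H]4Oc5cc(OCc6ccccc6)cc(OCc6ccccc6)c5C(=O)[C@@H]4O)ccc3OCc3ccccc3)c2)Oc2cc(OCc3ccccc3)cc(OCc3ccccc3)c21 | intermediate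
18 | CNP0201582.1, (2S)-naringenin-(3′→3′)-(2R,3R)-aromadendrin | O=C1C[C@@H](c2ccc(O)c(-c3cc([C@H]4Oc5cc(O)cc(O)c5C(=O)[C@@H]4O)ccc3O)c2)Oc2cc(O)cc(O)c21 | target

Total step count: 12. Longest linear sequence: 10 (steps 1–5, 7, 9, 10, 11, 12).

Steps most likely to fail

1. Step 11. The carbene may add to the aliphatic aldehyde instead, and that Breslow intermediate can expel the aryloxide (internal redox esterification). Control at C2 and C3 may also be lost if enolisation and cyclisation rates are mismatched. The fallback uses known chemistry, sets out from 11 and comes back at 17. Wittig methylenation of the aryl aldehyde (Ph3P=CH2, THF, 0 °C) would give the diene F1. Ring-closing metathesis (Grubbs II, CH2Cl2, 40 °C) would then form the same C3–C4 bond as the C3=C4 alkene of the (S)-2-aryl-2H-chromene F2, leaving the iridium-set C2 centre untouched. Arylation of 13 as in step 9 would give the flavene–flavanone F3. OsO4/NMO should add anti to the C2 aryl group to give the 2,3-trans-3,4-cis diol F4. MnO2 in CH2Cl2 should oxidise only the doubly activated benzylic C4 hydroxyl, which gives 17.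

2. Step 7. The lithium-chelated, electron-poor ortho-formyl phenoxide may attack slowly, and the product ether may re-ionise on iridium, with loss of branched selectivity and ee. The fallback sets out from 6 and comes back at 16. Sharpless asymmetric epoxidation (Ti(O-i-Pr)4, L-(+)-DIPT, t-BuOOH, −20 °C) would give the (2S,3S)-epoxy alcohol F5. The phenoxide of 9 (NaOH, dioxane/H2O, 60 °C; pinacol re-esterification if the boronate hydrolyses) should open it at the benzylic carbon with inversion to give the (2S,3R)-3-aryloxy-1,2-diol F6. Arylation of 13 as in step 9 would give the flavanone diol F7, a single diastereomer of 15. NaIO4 cleavage of the glycol then gives 16.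

3. Step 9. Slow insertion into the electron-rich, peri-substituted chromone may let protodeboronation of the boronate and rhodium-induced ionisation of the allyl aryl ether compete. The fallback sets out from 6 (with 13) and comes back at 14. The arylation is moved forward to the robust alcohol 6, where excess chromone, higher temperature or a Pd(II)/pyridine–oxazoline catalyst can be used, to give the flavanone cinnamyl alcohol F8. Methyl chloroformate and pyridine would give the carbonate F9. Iridium-catalysed etherification with 10 as in step 7, with excess 9 to buffer the methoxide by-product, then gives 14.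

Further compounds
F1 | step 11 | (S)-4,6-bis(benzyloxy)-2-vinylphenyl 1-arylallyl ether (diene, aryl Bpin retained) | C=C[C@H](Oc1cc(OCc2ccccc2)cc(OCc2ccccc2)c1C=C)c1ccc(OCc2ccccc2)c(-c2cc(B3OC(C)(C)C(C)(C)O3)ccc2OCc2ccccc2)c1
F2 | step 11 | (S)-5,7-bis(benzyloxy)-2-aryl-2H-chromene (aryl Bpin retained) | C1=Cc2c(OCc3ccccc3)cc(OCc3ccccc3)cc2O[C@@H]1c1ccc(OCc2ccccc2)c(-c2cc(B3OC(C)(C)C(C)(C)O3)ccc2OCc2ccccc2)c1
F3 | step 11 | (S)-2H-chromene carrying the (2S)-5,7-bis(benzyloxy)flavanone | C1=Cc2c(OCc3ccccc3)cc(OCc3ccccc3)cc2O[C@@H]1c1ccc(OCc2ccccc2)c(-c2cc([C@@H]3CC(=O)c4c(OCc5ccccc5)cc(OCc5ccccc5)cc4O3)ccc2OCc2ccccc2)c1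
F4 | step 11 | 2,3-trans-3,4-cis flavan-3,4-diol carrying the (2S)-flavanone | O=C1C[C@@H](c2ccc(OCc3ccccc3)c(-c3cc([C@H]4Oc5cc(OCc6ccccc6)cc(OCc6ccccc6)c5[C@H](O)[C@@H]4O)ccc3OCc3ccccc3)c2)Oc2cc(OCc3ccccc3)cc(OCc3ccccc3)c21
F5 | step 7 | (2S,3S)-3-aryl-2,3-epoxypropan-1-ol (aryl Bpin retained) | OC[C@@H]1O[C@H]1c1ccc(OCc2ccccc2)c(-c2cc(B3OC(C)(C)C(C)(C)O3)ccc2OCc2ccccc2)c1
F6 | step 7 | (2S,3R)-3-aryl-3-(3,5-bis(benzyloxy)-2-formylphenoxy)propane-1,2-diol (aryl Bpin retained) | OC[C@H](O)[C@H](Oc1cc(OCc2ccccc2)cc(OCc2ccccc2)c1C=O)c1ccc(OCc2ccccc2)c(-c2cc(B3OC(C)(C)C(C)(C)O3)ccc2OCc2ccccc2)c1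
F7 | step 7 | (2S,3R)-3-aryloxy-1,2-diol carrying the (2S)-flavanone | OC[C@H](O)[C@H](Oc1cc(OCc2ccccc2)cc(OCc2ccccc2)c1C=O)c1ccc(OCc2ccccc2)c(-c2cc([C@@H]3CC(=O)c4c(OCc5ccccc5)cc(OCc5ccccc5)cc4O3)ccc2OCc2ccccc2)c1
F8 | step 9 | (E)-cinnamyl alcohol carrying the (2S)-flavanone | OC/C=C/c1ccc(OCc2ccccc2)c(-c2cc([C@@H]3CC(=O)c4c(OCc5ccccc5)cc(OCc5ccccc5)cc4O3)ccc2OCc2ccccc2)c1
F9 | step 9 | (E)-cinnamyl methyl carbonate carrying the (2S)-flavanone | COC(=O)OC/C=C/c1ccc(OCc2ccccc2)c(-c2cc([C@@H]3CC(=O)c4c(OCc5ccccc5)cc(OCc5ccccc5)cc4O3)ccc2OCc2ccccc2)c1
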